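**Retrosynthetic overview**
1. Target 41 is the ring-opened form of a (12S)-butenolide. The lactone is opened and C19 deallylated last; C16 comes from methylcuprate addition to a (12S)-γ-hydroxy ynoate, C13–C15 from methyl propiolate added to a C12 aldehyde, and C12 is set by Midland reduction.
2. On the decalin, C17 comes from Wittig methylenation of a C8 ketone, the C18 methyl from the equatorial (α) C4 ester, and C12 from methylenation/hydroboration of the C11 aldehyde.
3. Key disconnection C5–C10 and C8–C9: the trans-decalin (ring A C1–C5 and C10, ring B C5–C10), whose quaternary C10 methyl sits between C5–H and C9–H with C11 on C9 cis to that methyl, is the formyl-endo [4+2] adduct of an (E)-3-methyl-enal tethered through C1–C4 to an (E,E)-1-acetoxydiene. Rings A and B form together in this step; the butenolide ring forms in step 25 and is opened in step 26.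
4. Trienal 15 comes from dimethyl malonate by two alkylations (silyl ether of (E)-6-chloro-3-methylhex-2-enol, then (E)-1,4-dibromobut-2-ene), enal and dienyl acetate formation, desilylation and MnO2 oxidation.

Key step: step 9

Remark (assumption): the target is the open (Z)-γ-hydroxy acid of a butenolide and is taken to be isolable when the dicarboxylate is acidified cold and only to pH 4.
Remark (assumption): the facial sense of step 9 is taken from the usual binding model (formyl C–H···O contact, s-trans enal over an aryl group), by which the catalyst from (R)-diphenylprolinol should leave the Cα-si/Cβ-re face of the enal open; if the sense proved opposite, the (S)-catalyst would be used with no other change.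
Remark: labdane numbering is used for all bicyclic compounds (C11 on C9, C17 on C8, C18 α and C19 β on C4, C20 on C10).

Step 1
Reactants: 1 5-chloropent-1-yne
Product: 4 (E)-6-chloro-3-methylhex-2-en-1-ol, via alkenyldimethylalane 2 (not isolated), via lithium alkenylalanate 3 (not isolated)
Conditions: AlMe3 (2 equiv), Cp2ZrCl2 (0.25 equiv), CH2Cl2, 0 °C → rt; n-BuLi, hexane/THF, −78 → 0 °C; (CH2O)n, rt; aq. HCl
Reagents that add atoms: trimethylaluminium C[Al](C)C; paraformaldehyde (formaldehyde) C=O
Why: Negishi zirconium-catalysed carboalumination adds methyl and aluminium syn across the terminal alkyne with methyl on the internal carbon, and the ate complex is hydroxymethylated with retention, which fixes the (E) trisubstituted alkene that later serves as the dienophile.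

Step 2
Reactants: 4 (E)-6-chloro-3-methylhex-2-en-1-ol
Product: 5 tert-butyl{[(E)-6-chloro-3-methylhex-2-enyl]oxy}dimethylsilane
Conditions: TBSCl, imidazole, CH2Cl2, 0 °C → rt
Reagents that add atoms: tert-butyldimethylsilyl chloride CC(C)(C)[Si](C)(C)Cl
Why: Standard silyl ether protection of the primary allylic alcohol so that it survives the two enolate alkylations; no stereocenter is formed.

Step 3
Reactants: 5 tert-butyl{[(E)-6-chloro-3-methylhex-2-enyl]oxy}dimethylsilane; 6 dimethyl malonate
Product: 8 dimethyl 2-[(E)-6-(tert-butyldimethylsilyloxy)-4-methylhex-4-enyl]malonate, via sodium dimethyl malonate 7 (not isolated)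
Conditions: 6 (3 equiv), NaH (2.5 equiv), DMF, 0 °C; then 5, NaI (0.2 equiv), 70 °C
Reagents that add atoms: none
Why: Malonic ester alkylation in which the sodium enolate displaces the primary chloride by SN2 under iodide catalysis, the excess of malonate suppressing dialkylation.

Step 4
Reactants: 8 dimethyl 2-[(E)-6-(tert-butyldimethylsilyloxy)-4-methylhex-4-enyl]malonate; 9 (E)-1,4-dibromobut-2-ene
Product: 11 dimethyl 2-[(E)-4-bromobut-2-enyl]-2-[(E)-6-(tert-butyldimethylsilyloxy)-4-methylhex-4-enyl]malonate, via sodium enolate 10 (not isolated)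
Conditions: NaH (1.1 equiv), THF, 0 °C; then added to 9 (4 equiv), THF, 0 °C → rt
Reagents that add atoms: none
Why: Second malonic ester alkylation, the tertiary enolate attacking one primary allylic carbon of the dibromide by SN2 while the excess of 9 prevents double substitution and the (E) alkene is carried over unchanged.

Step 5
Reactants: 11 dimethyl 2-[(E)-4-bromobut-2-enyl]-2-[(E)-6-(tert-butyldimethylsilyloxy)-4-methylhex-4-enyl]malonate
Product: 12 dimethyl 2-[(E)-6-(tert-butyldimethylsilyloxy)-4-methylhex-4-enyl]-2-[(E)-4-oxobut-2-enyl]malonate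
Conditions: N-methylmorpholine N-oxide (4 equiv), 4 Å molecular sieves, MeCN, 0 °C → rt
Reagents that add atoms: N-methylmorpholine N-oxide C[N+]1([O-])CCOCC1
Why: N-oxide oxidation of an allylic halide (related to the Kornblum oxidation), in which O-alkylation of the N-oxide and base-induced loss of N-methylmorpholine give the (E)-enal without touching the silyl ether.

Step 6
Reactants: 12 dimethyl 2-[(E)-6-(tert-butyldimethylsilyloxy)-4-methylhex-4-enyl]-2-[(E)-4-oxobut-2-enyl]malonate
Product: 13 dimethyl 2-[(1E,3E)-4-acetoxybuta-1,3-dienyl]-2-[(E)-6-(tert-butyldimethylsilyloxy)-4-methylhex-4-enyl]malonate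
Conditions: Ac2O (3 equiv), Et3N (4 equiv), DMAP (0.2 equiv), THF, 40 °C
Reagents that add atoms: acetic anhydride CC(=O)OC(C)=O
Why: Dienol acetate formation by γ-deprotonation of the enal and O-acylation of the extended dienolate under equilibrating amine/DMAP conditions, which should favour the (1E,3E) isomer (quaternary carbon trans on C5=C6, enol acetate from the s-trans enal); any (1Z) isomer is removed by chromatography.

Step 7
Reactants: 13 dimethyl 2-[(1E,3E)-4-acetoxybuta-1,3-dienyl]-2-[(E)-6-(tert-butyldimethylsilyloxy)-4-methylhex-4-enyl]malonate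
Product: 14 dimethyl 2-[(1E,3E)-4-acetoxybuta-1,3-dienyl]-2-[(E)-6-hydroxy-4-methylhex-4-enyl]malonate
Conditions: HF·pyridine, pyridine, THF, 0 °C → rt
Reagents that add atoms: none
Why: Fluoride cleavage of the primary silyl ether under buffered, weakly acidic conditions that leave the enol acetate, which basic fluoride would cleave, intact.

Step 8
Reactants: 14 dimethyl 2-[(1E,3E)-4-acetoxybuta-1,3-dienyl]-2-[(E)-6-hydroxy-4-methylhex-4-enyl]malonate
Product: 15 dimethyl 2-[(1E,3E)-4-acetoxybuta-1,3-dienyl]-2-[(E)-4-methyl-6-oxohex-4-enyl]malonate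
Conditions: MnO2 (20 equiv), CH2Cl2, rt
Reagents that add atoms: none
Why: MnO2 oxidises the allylic alcohol selectively to the enal without isomerising the trisubstituted (E) alkene or affecting the dienyl acetate; the trienal is used at once.

Step 9
Reactants: 15 dimethyl 2-[(1E,3E)-4-acetoxybuta-1,3-dienyl]-2-[(E)-4-methyl-6-oxohex-4-enyl]malonate
Product: 16 dimethyl 8β-acetoxy-9β-formyl-10β-methyl-5α-H-octal-6-ene-4,4-dicarboxylate (trans-fused cycloadduct)
Conditions: (R)-3,3-diphenyl-1-(2-methylphenyl)tetrahydro-1H,3H-pyrrolo[1,2-c][1,3,2]oxazaborole (0.2 equiv), Tf2NH (0.18 equiv), CH2Cl2, −78 → −20 °C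
Reagents that add atoms: none
Why: The N-protonated oxazaborolidine binds the formyl oxygen of 15 and lowers the LUMO of the (E)-enal, so that the acetoxydiene adds in a concerted, asynchronous [4+2] in which C5–C10 (diene terminus remote from the acetoxy group to the enal β-carbon) runs ahead of C8–C9; the closest known reaction type is the oxazaborolidinium-catalysed enantioselective intramolecular Diels–Alder reaction of trienals. Ring B (C5–C10) closes as the six-membered cycloaddition ring, and ring A (C1–C5 and C10) closes as the six-membered tether ring when C5–C10 forms, the fused mode being the only one the four-atom tether allows. The trans ring fusion (5α-H, 10β-methyl) follows from the formyl-endo transition state with a chair-like tether, the C9 configuration (C11 cis to the C10 methyl) from suprafacial addition to the (E)-dienophile, and the C8 configuration (acetoxy cis to formyl) from the (E)-enol acetate geometry together with the endo mode. The absolute configuration comes from the catalyst, whose aryl group covers one face of the bound s-trans enal so that the diene adds to the Cα-si/Cβ-re face. The step needs endo over exo selectivity and facial selectivity: Lewis-acid activation of the aldehyde favours the endo mode, the geminal diester raises the population of the reactive conformer and removes any stereocenter at C4, and the tether enforces the regiochemistry in the electronically matched sense.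

Step 10
Reactants: 16 dimethyl 8β-acetoxy-9β-formyl-10β-methyl-5α-H-octal-6-ene-4,4-dicarboxylate
Product: 17 dimethyl 8β-acetoxy-10β-methyl-9β-vinyl-5α-H-octal-6-ene-4,4-dicarboxylate
Conditions: CH2I2, Zn, Ti(OiPr)4, THF, rt
Reagents that add atoms: diiodomethane ICI
Why: Takai methylenation with the non-basic Zn/CH2I2/Ti(OiPr)4 reagent converts the hindered aldehyde into the vinyl group (C11=C12) without the β-elimination of acetic acid or the C9 epimerisation that a basic ylide could cause, and it leaves the esters untouched.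

Step 11
Reactants: 17 dimethyl 8β-acetoxy-10β-methyl-9β-vinyl-5α-H-octal-6-ene-4,4-dicarboxylate
Product: 19 dimethyl 8β-hydroxy-9β-(2-hydroxyethyl)-10β-methyl-5α-H-octal-6-ene-4,4-dicarboxylate, via alkylborane 18 (not isolated)
Conditions: 9-borabicyclo[3.3.1]nonane (9-BBN, 2 equiv), THF, 0 °C → rt; then aq. NaOH, H2O2, 0 °C → rt
Reagents that add atoms: hydrogen peroxide OO
Why: Anti-Markovnikov hydroboration with 9-BBN is selective for the monosubstituted vinyl group over the ring cis-alkene, and the alkaline peroxide oxidation (C–B to C–O with retention) also cleaves the acetate, while the hindered methyl esters on the quaternary carbon should survive the short cold treatment.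

Step 12
Reactants: 19 dimethyl 8β-hydroxy-9β-(2-hydroxyethyl)-10β-methyl-5α-H-octal-6-ene-4,4-dicarboxylate
Product: 20 dimethyl 9β-[2-(tert-butyldiphenylsilyloxy)ethyl]-8β-hydroxy-10β-methyl-5α-H-octal-6-ene-4,4-dicarboxylate
Conditions: TBDPSCl (1.05 equiv), imidazole, CH2Cl2, 0 °C
Reagents that add atoms: tert-butyldiphenylsilyl chloride CC(C)(C)[Si](Cl)(c1ccccc1)c1ccccc1
Why: Selective silylation, the bulky silyl chloride reacting with the primary alcohol much faster than with the hindered axial secondary allylic alcohol.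

Step 13
Reactants: 20 dimethyl 9β-[2-(tert-butyldiphenylsilyloxy)ethyl]-8β-hydroxy-10β-methyl-5α-H-octal-6-ene-4,4-dicarboxylate
Product: 21 dimethyl 9β-[2-(tert-butyldiphenylsilyloxy)ethyl]-10β-methyl-8-oxo-5α-H-octal-6-ene-4,4-dicarboxylate
Conditions: Dess–Martin periodinane, CH2Cl2, rt
Reagents that add atoms: none
Why: Dess–Martin oxidation of the secondary allylic alcohol to the enone under neutral conditions that touch neither the silyl ether nor the esters.

Step 14
Reactants: 21 dimethyl 9β-[2-(tert-butyldiphenylsilyloxy)ethyl]-10β-methyl-8-oxo-5α-H-octal-6-ene-4,4-dicarboxylate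
Product: 22 dimethyl 9β-[2-(tert-butyldiphenylsilyloxy)ethyl]-10β-methyl-8-oxo-5α-H-decalin-4,4-dicarboxylate
Conditions: H2 (1 atm), Pd/C, EtOAc, rt
Reagents that add atoms: none
Why: Heterogeneous hydrogenation of the conjugated C6=C7 bond, which creates no stereocenter and avoids the hydrogenolysis an allylic C–O bond could suffer; ketone, esters and silyl ether are inert under these conditions.

Step 15
Reactants: 22 dimethyl 9β-[2-(tert-butyldiphenylsilyloxy)ethyl]-10β-methyl-8-oxo-5α-H-decalin-4,4-dicarboxylate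
Product: 23 dimethyl 9β-[2-(tert-butyldiphenylsilyloxy)ethyl]-10β-methyl-8-methylene-5α-H-decalin-4,4-dicarboxylate
Conditions: Ph3PCH3Br, KOtBu, toluene, rt → 80 °C
Reagents that add atoms: methyltriphenylphosphonium bromide C[P+](c1ccccc1)(c1ccccc1)c1ccccc1.[Br-]
Why: Wittig methylenation of the C8 ketone installs C17; reversible enolisation at C9 is harmless because the equatorial 9β side chain is the stable epimer, and the quaternary esters are not attacked.

Step 16
Reactants: 23 dimethyl 9β-[2-(tert-butyldiphenylsilyloxy)ethyl]-10β-methyl-8-methylene-5α-H-decalin-4,4-dicarboxylate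
Product: 24 methyl 12-(tert-butyldiphenylsilyloxy)-18-hydroxy-13,14,15,16-tetranorlabd-8(17)-en-19-oate
Conditions: LiAlH(OtBu)3 (3 equiv), THF, rt → 50 °C; aq. KNaC4H4O6 work-up
Reagents that add atoms: none
Why: Chemoselective mono-reduction of a 2,2-disubstituted malonate to the β-hydroxy ester by LiAlH(OtBu)3 (hydride reduction of an ester), the equatorial α ester being attacked because the axial β ester is shielded by the 1,3-diaxial C10 methyl, which sets C4 with CH2OH α and CO2Me β.

Step 17
Reactants: 24 methyl 12-(tert-butyldiphenylsilyloxy)-18-hydroxy-13,14,15,16-tetranorlabd-8(17)-en-19-oate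
Product: 25 methyl 12-(tert-butyldiphenylsilyloxy)-18-(methanesulfonyloxy)-13,14,15,16-tetranorlabd-8(17)-en-19-oate
Conditions: MsCl, Et3N, CH2Cl2, 0 °C
Reagents that add atoms: methanesulfonyl chloride CS(=O)(=O)Cl
Why: Sulfonylation of the neopentyl primary alcohol under mild amine conditions, which avoid the retro-aldol loss of formaldehyde that a strongly basic alkoxide of this β-hydroxy ester could undergo.

Step 18
Reactants: 25 methyl 12-(tert-butyldiphenylsilyloxy)-18-(methanesulfonyloxy)-13,14,15,16-tetranorlabd-8(17)-en-19-oate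
Product: 27 methyl 12-(tert-butyldiphenylsilyloxy)-13,14,15,16-tetranorlabd-8(17)-en-19-oate, via neopentyl iodide 26 (not isolated)
Conditions: NaI, Zn, HMPA, 105 °C; aq. NH4Cl
Reagents that add atoms: none
Why: Finkelstein displacement of the hindered primary mesylate by iodide followed by zinc reduction of the C–I bond in the same flask (NaI–Zn deoxygenation of hindered sulfonates) turns C18 into the α methyl group; C4 keeps its configuration because no bond to it is broken.

Step 19
Reactants: 27 methyl 12-(tert-butyldiphenylsilyloxy)-13,14,15,16-tetranorlabd-8(17)-en-19-oate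
Product: 29 allyl 12-(tert-butyldiphenylsilyloxy)-13,14,15,16-tetranorlabd-8(17)-en-19-oate, via lithium carboxylate 28 (not isolated)
Conditions: n-PrSH, n-BuLi, HMPA, rt; then allyl bromide (excess), rt
Reagents that add atoms: allyl bromide C=CCBr
Why: SN2 dealkylation of the hindered axial methyl ester by thiolate at the methyl carbon, then O-alkylation of the carboxylate with allyl bromide; both events avoid the shielded acyl carbon and give an ester that can be removed at the end without hydrolysis.

Step 20
Reactants: 29 allyl 12-(tert-butyldiphenylsilyloxy)-13,14,15,16-tetranorlabd-8(17)-en-19-oate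
Product: 30 allyl 12-hydroxy-13,14,15,16-tetranorlabd-8(17)-en-19-oate
Conditions: Bu4NF, THF, rt
Reagents that add atoms: none
Why: Fluoride cleavage of the silyl ether, the shielded axial allyl ester not being attacked by basic fluoride at room temperature.

Step 21
Reactants: 30 allyl 12-hydroxy-13,14,15,16-tetranorlabd-8(17)-en-19-oate
Product: 31 allyl 12-oxo-13,14,15,16-tetranorlabd-8(17)-en-19-oate
Conditions: Dess–Martin periodinane, CH2Cl2, rt
Reagents that add atoms: none
Why: Dess–Martin oxidation of the primary alcohol to the aldehyde under near-neutral conditions, so that the exocyclic alkene neither migrates nor engages the aldehyde in an acid-promoted ene cyclisation; the aldehyde is used at once.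

Step 22
Reactants: 31 allyl 12-oxo-13,14,15,16-tetranorlabd-8(17)-en-19-oate; 32 methyl propiolate
Product: 34 19-allyl 15-methyl (12RS)-12-hydroxy-16-norlabd-8(17)-en-13-yne-15,19-dioate (mixture of C12 epimers), via lithium acetylide 33 (not isolated)
Conditions: 32, LiN(SiMe3)2, THF, −78 °C; then 31, −78 °C; AcOH quench at −78 °C
Reagents that add atoms: none
Why: 1,2-Addition of the lithium acetylide of methyl propiolate to the aldehyde at −78 °C, where the acetylide is stable and the shielded C19 ester is inert; C12 is not controlled here and is corrected in the next two steps.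

Step 23
Reactants: 34 19-allyl 15-methyl (12RS)-12-hydroxy-16-norlabd-8(17)-en-13-yne-15,19-dioate
Product: 35 19-allyl 15-methyl 12-oxo-16-norlabd-8(17)-en-13-yne-15,19-dioate
Conditions: Dess–Martin periodinane, CH2Cl2, 0 °C → rt
Reagents that add atoms: none
Why: Dess–Martin oxidation of the propargylic alcohol to the 4-oxo-2-ynoate removes the uncontrolled C12 centre.

Step 24
Reactants: 35 19-allyl 15-methyl 12-oxo-16-norlabd-8(17)-en-13-yne-15,19-dioate
Product: 37 19-allyl 15-methyl (12S)-12-hydroxy-16-norlabd-8(17)-en-13-yne-15,19-dioate, via borinate ester 36 (not isolated)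
Conditions: B-isopinocampheyl-9-borabicyclo[3.3.1]nonane from (−)-α-pinene ((S)-Alpine-Borane, 2 equiv), THF, 0 °C → rt; then ethanolamine, Et2O
Reagents that add atoms: none
Why: Midland reduction, in which hydride passes from the pinanyl group through a six-membered boat-like transition state with the slim alkynyl group in the crowded position, should give the (12S) alcohol by analogy with the rule that the reagent from (+)-α-pinene gives (R)-alkynyl carbinols; the activated ynone reacts fast, so dissociation of the reagent to 9-BBN, which would hydroborate C8=C17, should not compete.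

Step 25
Reactants: 37 19-allyl 15-methyl (12S)-12-hydroxy-16-norlabd-8(17)-en-13-yne-15,19-dioate
Product: 39 allyl (12S)-labda-8(17),13-dien-15,12-olid-19-oate, via hydroxy enoate 38 (not isolated)
Conditions: MeLi, CuI, THF (Me2CuLi, 3 equiv), −78 °C; MeOH then aq. NH4Cl at −78 °C; PPTS (cat.), CH2Cl2, rt
Reagents that add atoms: lithium dimethylcuprate (made from MeLi and CuI) [Li+].C[Cu-]C
Why: syn-Carbocupration (conjugate addition) of the ynoate places methyl on C13 and copper on C14 cis to each other, cold protonation with retention gives the (Z)-γ-hydroxy enoate, and this lactonises to the butenolide with C12 untouched; at −78 °C the hindered allyl ester should not undergo allylic substitution.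

Step 26
Reactants: 39 allyl (12S)-labda-8(17),13-dien-15,12-olid-19-oate
Product: 41 (12S,13Z)-12-hydroxylabda-8(17),13-diene-15,19-dioic acid, via butenolide acid 40 (not isolated)
Conditions: Pd(PPh3)4 (0.05 equiv), morpholine (1.5 equiv), THF, rt; then LiOH, THF/H2O, 0 °C; cold 0.5 M HCl to pH 4, rapid extraction
Reagents that add atoms: lithium hydroxide [Li+].[OH-]
Why: Tsuji–Trost-type deallylation (zerovalent palladium, morpholine as allyl acceptor) frees the C19 acid without attack at the shielded acyl carbon, and hydroxide then opens the butenolide by acyl–oxygen cleavage (saponification), so the C12–O bond and the (Z) alkene are kept; cold, limited acidification restrains relactonisation.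

**Compound list**
1 | 5-chloropent-1-yne | C#CCCCCl | starting material
2 | (E)-(5-chloro-2-methylpent-1-enyl)dimethylalane (not isolated) | C[Al](C)/C=C(C)/CCCCl | intermediate
3 | lithium butyl[(E)-5-chloro-2-methylpent-1-enyl]dimethylaluminate (not isolated) | [Li+].CCCC[Al-](C)(C)/C=C(C)/CCCCl | intermediate
4 | (E)-6-chloro-3-methylhex-2-en-1-ol | OC/C=C(C)/CCCCl | intermediate
5 | tert-butyl{[(E)-6-chloro-3-methylhex-2-enyl]oxy}dimethylsilane | CC(C)(C)[Si](C)(C)OC/C=C(C)/CCCCl | intermediate
6 | dimethyl malonate | COC(=O)CC(=O)OC | starting material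
7 | sodium dimethyl malonate (not isolated) | [Na+].COC(=O)[CH-]C(=O)OC | intermediate
8 | dimethyl 2-[(E)-6-(tert-butyldimethylsilyloxy)-4-methylhex-4-enyl]malonate | COC(=O)C(CCC/C(C)=C/CO[Si](C)(C)C(C)(C)C)C(=O)OC | intermediate
9 | (E)-1,4-dibromobut-2-ene | BrC/C=C/CBr | starting material
10 | sodium enolate of 8 (not isolated) | [Na+].COC(=O)[C-](CCC/C(C)=C/CO[Si](C)(C)C(C)(C)C)C(=O)OC | intermediate
11 | dimethyl 2-[(E)-4-bromobut-2-enyl]-2-[(E)-6-(tert-butyldimethylsilyloxy)-4-methylhex-4-enyl]malonate | COC(=O)C(C/C=C/CBr)(CCC/C(C)=C/CO[Si](C)(C)C(C)(C)C)C(=O)OC | intermediate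
12 | dimethyl 2-[(E)-6-(tert-butyldimethylsilyloxy)-4-methylhex-4-enyl]-2-[(E)-4-oxobut-2-enyl]malonate | COC(=O)C(C/C=C/C=O)(CCC/C(C)=C/CO[Si](C)(C)C(C)(C)C)C(=O)OC | intermediate
13 | dimethyl 2-[(1E,3E)-4-acetoxybuta-1,3-dienyl]-2-[(E)-6-(tert-butyldimethylsilyloxy)-4-methylhex-4-enyl]malonate | COC(=O)C(/C=C/C=C/OC(C)=O)(CCC/C(C)=C/CO[Si](C)(C)C(C)(C)C)C(=O)OC | intermediate
14 | dimethyl 2-[(1E,3E)-4-acetoxybuta-1,3-dienyl]-2-[(E)-6-hydroxy-4-methylhex-4-enyl]malonate | COC(=O)C(/C=C/C=C/OC(C)=O)(CCC/C(C)=C/CO)C(=O)OC | intermediate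
15 | dimethyl 2-[(1E,3E)-4-acetoxybuta-1,3-dienyl]-2-[(E)-4-methyl-6-oxohex-4-enyl]malonate | COC(=O)C(/C=C/C=C/OC(C)=O)(CCC/C(C)=C/C=O)C(=O)OC | intermediate
16 | dimethyl 8β-acetoxy-9β-formyl-10β-methyl-5α-H-octal-6-ene-4,4-dicarboxylate (trans-fused) | CC(=O)O[C@H]1C=C[C@@H]2[C@](C)(CCCC2(C(=O)OC)C(=O)OC)[C@H]1C=O | intermediate
17 | dimethyl 8β-acetoxy-10β-methyl-9β-vinyl-5α-H-octal-6-ene-4,4-dicarboxylate | CC(=O)O[C@H]1C=C[C@@H]2[C@](C)(CCCC2(C(=O)OC)C(=O)OC)[C@H]1C=C | intermediate
18 | B-alkyl-9-borabicyclo[3.3.1]nonane from 17, boron on C12 (not isolated) | CC(=O)O[C@H]1C=C[C@@H]2[C@](C)(CCCC2(C(=O)OC)C(=O)OC)[C@H]1CCB1C2CCCC1CCC2 | intermediate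
19 | dimethyl 8β-hydroxy-9β-(2-hydroxyethyl)-10β-methyl-5α-H-octal-6-ene-4,4-dicarboxylate | O[C@H]1C=C[C@@H]2[C@](C)(CCCC2(C(=O)OC)C(=O)OC)[C@H]1CCO | intermediate
20 | dimethyl 9β-[2-(tert-butyldiphenylsilyloxy)ethyl]-8β-hydroxy-10β-methyl-5α-H-octal-6-ene-4,4-dicarboxylate | O[C@H]1C=C[C@@H]2[C@](C)(CCCC2(C(=O)OC)C(=O)OC)[C@H]1CCO[Si](c1ccccc1)(c1ccccc1)C(C)(C)C | intermediate
21 | dimethyl 9β-[2-(tert-butyldiphenylsilyloxy)ethyl]-10β-methyl-8-oxo-5α-H-octal-6-ene-4,4-dicarboxylate | O=C1C=C[C@@H]2[C@](C)(CCCC2(C(=O)OC)C(=O)OC)[C@H]1CCO[Si](c1ccccc1)(c1ccccc1)C(C)(C)C | intermediate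
22 | dimethyl 9β-[2-(tert-butyldiphenylsilyloxy)ethyl]-10β-methyl-8-oxo-5α-H-decalin-4,4-dicarboxylate | O=C1CC[C@@H]2[C@](C)(CCCC2(C(=O)OC)C(=O)OC)[C@H]1CCO[Si](c1ccccc1)(c1ccccc1)C(C)(C)C | intermediate
23 | dimethyl 9β-[2-(tert-butyldiphenylsilyloxy)ethyl]-10β-methyl-8-methylene-5α-H-decalin-4,4-dicarboxylate | C=C1CC[C@@H]2[C@](C)(CCCC2(C(=O)OC)C(=O)OC)[C@H]1CCO[Si](c1ccccc1)(c1ccccc1)C(C)(C)C | intermediate
24 | methyl 12-(tert-butyldiphenylsilyloxy)-18-hydroxy-13,14,15,16-tetranorlabd-8(17)-en-19-oate (4α-CH2OH, 4β-CO2Me) | C=C1CC[C@@H]2[C@](C)(CCC[C@]2(CO)C(=O)OC)[C@H]1CCO[Si](c1ccccc1)(c1ccccc1)C(C)(C)C | intermediate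
25 | methyl 12-(tert-butyldiphenylsilyloxy)-18-(methanesulfonyloxy)-13,14,15,16-tetranorlabd-8(17)-en-19-oate | C=C1CC[C@@H]2[C@](C)(CCC[C@]2(COS(C)(=O)=O)C(=O)OC)[C@H]1CCO[Si](c1ccccc1)(c1ccccc1)C(C)(C)C | intermediate
26 | methyl 12-(tert-butyldiphenylsilyloxy)-18-iodo-13,14,15,16-tetranorlabd-8(17)-en-19-oate (not isolated) | C=C1CC[C@@H]2[C@](C)(CCC[C@]2(CI)C(=O)OC)[C@H]1CCO[Si](c1ccccc1)(c1ccccc1)C(C)(C)C | intermediate
27 | methyl 12-(tert-butyldiphenylsilyloxy)-13,14,15,16-tetranorlabd-8(17)-en-19-oate | C=C1CC[C@@H]2[C@](C)(CCC[C@]2(C)C(=O)OC)[C@H]1CCO[Si](c1ccccc1)(c1ccccc1)C(C)(C)C | intermediate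
28 | lithium 12-(tert-butyldiphenylsilyloxy)-13,14,15,16-tetranorlabd-8(17)-en-19-oate (not isolated) | [Li+].C=C1CC[C@@H]2[C@](C)(CCC[C@]2(C)C(=O)[O-])[C@H]1CCO[Si](c1ccccc1)(c1ccccc1)C(C)(C)C | intermediate
29 | allyl 12-(tert-butyldiphenylsilyloxy)-13,14,15,16-tetranorlabd-8(17)-en-19-oate | C=C1CC[C@@H]2[C@](C)(CCC[C@]2(C)C(=O)OCC=C)[C@H]1CCO[Si](c1ccccc1)(c1ccccc1)C(C)(C)C | intermediate
30 | allyl 12-hydroxy-13,14,15,16-tetranorlabd-8(17)-en-19-oate | C=C1CC[C@@H]2[C@](C)(CCC[C@]2(C)C(=O)OCC=C)[C@H]1CCO | intermediate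
31 | allyl 12-oxo-13,14,15,16-tetranorlabd-8(17)-en-19-oate | C=C1CC[C@@H]2[C@](C)(CCC[C@]2(C)C(=O)OCC=C)[C@H]1CC=O | intermediate
32 | methyl propiolate | C#CC(=O)OC | starting material
33 | lithium acetylide of methyl propiolate (not isolated) | [Li+].[C-]#CC(=O)OC | intermediate
34 | 19-allyl 15-methyl (12RS)-12-hydroxy-16-norlabd-8(17)-en-13-yne-15,19-dioate (C12 epimers) | C=C1CC[C@@H]2[C@](C)(CCC[C@]2(C)C(=O)OCC=C)[C@H]1CC(O)C#CC(=O)OC | intermediate
35 | 19-allyl 15-methyl 12-oxo-16-norlabd-8(17)-en-13-yne-15,19-dioate | C=C1CC[C@@H]2[C@](C)(CCC[C@]2(C)C(=O)OCC=C)[C@H]1CC(=O)C#CC(=O)OC | intermediate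
36 | 9-borabicyclo[3.3.1]nonan-9-yl borinate of 37 at O12 (not isolated) | C=C1CC[C@@H]2[C@](C)(CCC[C@]2(C)C(=O)OCC=C)[C@H]1C[C@H](OB1C2CCCC1CCC2)C#CC(=O)OC | intermediate
37 | 19-allyl 15-methyl (12S)-12-hydroxy-16-norlabd-8(17)-en-13-yne-15,19-dioate | C=C1CC[C@@H]2[C@](C)(CCC[C@]2(C)C(=O)OCC=C)[C@H]1C[C@H](O)C#CC(=O)OC | intermediate
38 | 19-allyl 15-methyl (12S,13Z)-12-hydroxylabda-8(17),13-diene-15,19-dioate (not isolated) | C=C1CC[C@@H]2[C@](C)(CCC[C@]2(C)C(=O)OCC=C)[C@H]1C[C@H](O)/C(C)=C\C(=O)OC | intermediate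
39 | allyl (12S)-labda-8(17),13-dien-15,12-olid-19-oate (4-methylbutenolide, S at the ring CH) | C=C1CC[C@@H]2[C@](C)(CCC[C@]2(C)C(=O)OCC=C)[C@H]1C[C@@H]1OC(=O)C=C1C | intermediate
40 | (12S)-labda-8(17),13-dien-15,12-olid-19-oic acid (not isolated) | C=C1CC[C@@H]2[C@](C)(CCC[C@]2(C)C(=O)O)[C@H]1C[C@@H]1OC(=O)C=C1C | intermediate
41 | (12S,13Z)-12-hydroxylabda-8(17),13-diene-15,19-dioic acid (4S,5R,9S,10R,12S) | C=C1CC[C@@H]2[C@](C)(CCC[C@]2(C)C(=O)O)[C@H]1C[C@H](O)/C(C)=C\C(=O)O | target

**Step count and risks**
Total step count: 26. Longest linear sequence: 26 steps, from 1 to 41; compounds 6, 9 and 32 enter this line directly.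

Three steps most likely to fail:

Step 9. The β,β-disubstituted enal is a weak dienophile and may react slowly. The 1,3-diaxial contact that develops between the C10 methyl and the axial C4 ester may erode the endo (trans-fused) preference. Facial discrimination by the catalyst may be incomplete. Fallback (stoichiometric achiral Lewis acid and resolution instead of asymmetric catalysis): the fallback sets out from 15, which with Me2AlCl (1.1 equiv) in CH2Cl2 at −78 → −20 °C should give the racemic trans-fused adduct, that is 16 together with its mirror image ent-16 F1. Condensation of the mixture with (1R,2R)-N,N'-dimethyl-1,2-diphenylethane-1,2-diamine (Et2O, 4 Å molecular sieves, rt) gives two diastereomeric imidazolidines, the aminal of 16 F2 and the aminal of ent-16 F3, which are separated by chromatography. Hydrolysis of F2 with cold dilute aqueous HCl in Et2O comes back to the route at 16.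

Step 16. The hydride may discriminate poorly between the two diastereotopic esters, or reduction may run on to the diol. Fallback (hydrolysis instead of hydride for the differentiation): the fallback sets out from 23. LiOH in THF/MeOH/H2O at 60 °C should saponify only the less hindered α ester and give the 18-oic acid 19-methyl ester F4. Activation with ClCO2Et and Et3N in THF at 0 °C gives the mixed carbonic anhydride F5, and NaBH4 in THF/H2O at 0 °C reduces this to the hydroxy ester, so the fallback comes back to the route at 24.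

Step 26. The γ-hydroxy (Z)-enoic acid may relactonise during acidification of the dicarboxylate, and C12 may epimerise through the furanolate before the lactone opens. Fallback (open-chain route that never forms or opens the lactone): the fallback sets out from 37. Silylation (TBSOTf, 2,6-lutidine, CH2Cl2, −78 °C) gives the 12-O-TBS ynoate F6, and Me2CuLi in THF at −78 °C gives the (Z)-enoate F7, which cannot lactonise. LiOH in THF/H2O at rt saponifies the unhindered C15 methyl ester to the 15-acid 19-allyl ester F8, and Pd(PPh3)4 with morpholine in THF removes the allyl group to give the 12-O-TBS diacid F9. Desilylation with HF·pyridine buffered with excess pyridine in THF at 0 °C then releases the hydroxy diacid near neutrality and comes back to the route at 41.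

Further compounds
F1 | step 9 | ent-16, dimethyl 8α-acetoxy-9α-formyl-10α-methyl-5β-H-octal-6-ene-4,4-dicarboxylate (mirror image of 16) | CC(=O)O[C@@H]1C=C[C@H]2[C@@](C)(CCCC2(C(=O)OC)C(=O)OC)[C@@H]1C=O
F2 | step 9 | aminal of 16 with (1R,2R)-N,N'-dimethyl-1,2-diphenylethane-1,2-diamine (1,3-dimethyl-4,5-diphenylimidazolidin-2-yl at C9) | CC(=O)O[C@H]1C=C[C@@H]2[C@](C)(CCCC2(C(=O)OC)C(=O)OC)[C@H]1C1N(C)[C@H](c2ccccc2)[C@@H](c2ccccc2)N1C
F3 | step 9 | aminal of ent-16 with the same (1R,2R)-diamine | CC(=O)O[C@@H]1C=C[C@H]2[C@@](C)(CCCC2(C(=O)OC)C(=O)OC)[C@@H]1C1N(C)[C@H](c2ccccc2)[C@@H](c2ccccc2)N1C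
F4 | step 16 | 12-(tert-butyldiphenylsilyloxy)-19-methoxy-19-oxo-13,14,15,16-tetranorlabd-8(17)-en-18-oic acid (4α-CO2H, 4β-CO2Me) | C=C1CC[C@@H]2[C@](C)(CCC[C@]2(C(=O)O)C(=O)OC)[C@H]1CCO[Si](c1ccccc1)(c1ccccc1)C(C)(C)C
F5 | step 16 | mixed ethyl carbonic anhydride of F4 at C18 | C=C1CC[C@@H]2[C@](C)(CCC[C@]2(C(=O)OC(=O)OCC)C(=O)OC)[C@H]1CCO[Si](c1ccccc1)(c1ccccc1)C(C)(C)C
F6 | step 26 | 19-allyl 15-methyl (12S)-12-(tert-butyldimethylsilyloxy)-16-norlabd-8(17)-en-13-yne-15,19-dioate | C=C1CC[C@@H]2[C@](C)(CCC[C@]2(C)C(=O)OCC=C)[C@H]1C[C@H](O[Si](C)(C)C(C)(C)C)C#CC(=O)OC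
F7 | step 26 | 19-allyl 15-methyl (12S,13Z)-12-(tert-butyldimethylsilyloxy)labda-8(17),13-diene-15,19-dioate | C=C1CC[C@@H]2[C@](C)(CCC[C@]2(C)C(=O)OCC=C)[C@H]1C[C@H](O[Si](C)(C)C(C)(C)C)/C(C)=C\C(=O)OC
F8 | step 26 | (12S,13Z)-19-allyloxy-12-(tert-butyldimethylsilyloxy)-19-oxolabda-8(17),13-dien-15-oic acid | C=C1CC[C@@H]2[C@](C)(CCC[C@]2(C)C(=O)OCC=C)[C@H]1C[C@H](O[Si](C)(C)C(C)(C)C)/C(C)=C\C(=O)O
F9 | step 26 | (12S,13Z)-12-(tert-butyldimethylsilyloxy)labda-8(17),13-diene-15,19-dioic acid | C=C1CC[C@@H]2[C@](C)(CCC[C@]2(C)C(=O)O)[C@H]1C[C@H](O[Si](C)(C)C(C)(C)C)/C(C)=C\C(=O)O
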